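**Remark:** gustastatin has no stereocentre, so names and SMILES carry no stereodescriptors. LiN(iPr)2 (LDA) is taken as a bought solution.

## The problem

Gustastatin (23) is a depside. Ring A, a 2-hydroxy-4-methoxy-6-(2-oxoheptyl)benzoyl unit, is joined through its C1 carboxyl to the C4 oxygen of ring B, methyl 4-hydroxy-2-methoxy-6-(2-oxoheptyl)benzoate. There is no stereocentre, so nothing has to be controlled or relayed in three dimensions. The difficulty is regiochemistry and functional-group tolerance.

Each ring carries the same ArCH2C(=O)C5H11 chain ortho to an ester carbonyl. Whenever that carbonyl is activated, the enol oxygen of the chain can attack it and close a 3-pentylisocoumarin. The ring A aryl ester is the most exposed, because its leaving group is a phenoxide; the finished depside therefore tolerates neither strong base nor strong acid. The central C(=O)–O bond is also flanked by two ortho substituents and is hard to make. The oxygen pattern must be differentiated as well: ring A has a free 2-OH and a 4-OMe, ring B a 2-OMe and an acylated 4-O.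

The feature that enables the plan lies in ring A. C1 has the oxygen-bearing C2 on one side and the chain-bearing C6 on the other. In a 2-alkoxy-4-methoxybenzoic acid, C6 is the only ortho C–H bond, and it is meta to both alkoxy groups, so electrophilic substitution would not reach it but a carboxylate-bound metal would.

## Retrosynthesis

**End game.** Gustastatin 23 is traced to its O-benzyl ether 22, and 22 to the mono-dioxolane 21. The bonds cut are only O–CH2Ph and the two ketal C–O bonds. Hydrogenolysis is placed last because it is neutral and the unmasked keto depside is the most fragile compound of the route. The forward steps must hydrolyse one dioxolane without letting the freed ketone displace the ring B phenol.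

**Depside bond.** Cutting the aryl ester C(=O)–O bond of 21 gives ring A acid 13 and ring B phenol 20. This is the most convergent cut, and it splits the molecule into halves of equal size that share the hexanoyl carbon source 5. The ring A ketone must be masked in 13, because an activated acid with a free ortho 2-oxoheptyl group would collapse to an isocoumarin at once. The ring B ketone sits beside a much less reactive methyl ester and can stay free. The forward reaction has to acylate a phenol with a 2,6-disubstituted benzoic acid under mild base.

**Ring A acid from an isocoumarin.** Acid 13 comes from allyl ester 12 by deallylation, 12 from keto ester 11 by ketalisation, and 11 from isocoumarin 9 through the potassium keto carboxylate 10. No skeletal bond is cut. The lactone C–O bond of 9 is opened by hydroxide and the carboxylate is capped by alkylation, so no acyl activation occurs while the ketone is free. An allyl ester is chosen because it comes off under neutral conditions from a hindered benzoate, where a methyl ester would need forcing base.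

**Key disconnection.** Isocoumarin 9 is cut at the C6–CH2 bond and at the lactone C–O bond, giving 2-(benzyloxy)-4-methoxybenzoic acid 3 and the hexanoyl sulfoxonium ylide 7; keto acid 8 is the unisolated link. Compared with a lateral-lithiation route to ring A, this cut starts from an acid that already has the correct O-methyl group and needs no hindered ester hydrolysis. Compared with electrophilic chemistry, it reaches the one ring position that is electronically deactivated. The precursor is a monosubstituted-chain-free benzoic acid; the forward reaction must deliver all seven chain carbons to C6 only.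

**Key-step partners.** Acid 3 comes from benzyl ester 2, and 2 from commercial 2-hydroxy-4-methoxybenzoic acid 1 by double benzylation. Ylide 7 comes from trimethylsulfoxonium iodide 4 and hexanoyl chloride 5 through methylide 6. These are routine O–C and C–C(=O) disconnections.

**Ring B.** Phenol 20 comes from benzyl ether 19. Keto ester 19 is cut at the CH2–C(=O) bond into toluate 17 (through its lithio derivative 18) and Weinreb amide 14, which is made from 5. Toluate 17 comes from methyl orsellinate 15 through mono-benzyl ether 16. Here the benzylic carbon and the methyl ester are already present in 15, so lateral lithiation is shorter than a second C–H activation. The forward acylation must stop at the ketone and must not let the enolate close onto the ester.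

## Roads not taken

**Alternative 1:** aryne insertion for ring B. The cut removes the C6–CH2 and C1–C(=O) bonds of ring B together. In the forward step CsF converts the silyl triflate A2 into its aryne, the anion of dimethyl malonate A3 adds at the carbon remote from the methoxy group, and the aryl anion takes one ester group, giving homophthalate A1.
- Merits: two C–C bonds form in one metal-free step, the methoxy group fixes the regiochemistry, and the aromatic ester arrives directly as the methyl ester ring B needs, with no lactone detour.
- Weak points: A2 needs several steps of phenol silylation and triflation. A1 carries an acetate ester, not the pentyl ketone, so the aliphatic ester must be converted selectively beside the aromatic one. Simple arylation of the malonate competes. Ring A is not addressed; a methyl 2,6-disubstituted benzoate made this way would still need a harsh hydrolysis.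
- Comparison: the aryne route is more elegant for the ortho pair. The chosen plan sets against it four steps from 15 to 20 and a one-step chain installation on ring A from acid 3.

**Alternative 2:** biomimetic aromatisation of ring A on the preformed ester. The cut is the C1–C6 bond of ring A. In the forward step the C2 methylene of trioxo ester A5 adds to the C7 ketone and the aldol dehydrates, giving the resorcylate A4.
- Merits: the hindered depside bond is made at the open-chain stage, by trapping an acylketene with the ring B phenol, so no hindered esterification is needed. In this respect it is better than the chosen plan.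
- Weak points: A5 is a polycarbonyl compound that takes several steps and careful handling. Both ketones must be ketalised. The aromatisation and the later selective 4-O-methylation of A4 use base in the presence of the labile aryl ester.
- Comparison: the chosen plan has the harder esterification (step 13). It sets against this stable aromatic intermediates, a ring A methyl ether present from the start, and only one ketal.

**Alternative 3:** Diels–Alder benzannulation of ring A. The cut removes the C1–C2 and C5–C6 bonds of ring A. In the forward step diene A8 adds to the triple bond of the ring B ynoate A7, and loss of methanol and of the silyl group gives bis-dioxolane A6.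
- Merits: ring A appears with its OH and OMe already differentiated, with no benzyl group, and the ester is made on an unhindered ynoic acid.
- Weak points: a β-alkyl ynoate is a slow dienophile and A8 is heat- and acid-sensitive. The propargylic CH2 next to the ketal can isomerise to an allene. Aryl ynoates accept phenoxide in conjugate addition during their own preparation. Two ketals must be removed at the end.
- Comparison: A6 is closer to the target than 21 and saves one deprotection. The chosen plan sets against this commercial aromatic starting materials and reaction types with close precedent at every stage.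

Key step: step 4

## Route

Step 1
Reactants: 1 2-hydroxy-4-methoxybenzoic acid
Product: 2 benzyl 2-(benzyloxy)-4-methoxybenzoate
Conditions: BnBr, K2CO3, DMF, 60 °C
Reagents that add atoms: benzyl bromide, BrCc1ccccc1
Why: Williamson alkylation of both the carboxylate and the phenoxide; warming in DMF overcomes the hydrogen bond of the salicylate OH.

Step 2
Reactants: 2 benzyl 2-(benzyloxy)-4-methoxybenzoate
Product: 3 2-(benzyloxy)-4-methoxybenzoic acid
Conditions: NaOH, THF/MeOH/H2O, 60 °C; then aq HCl
Reagents that add atoms: sodium hydroxide, [Na+].[OH-]
Why: Saponification of the benzyl ester by acyl substitution; the benzyl ether and methyl ether are inert to hydroxide.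

Step 3
Reactants: 4 trimethylsulfoxonium iodide; 5 hexanoyl chloride
Product: 7 1-(dimethyl(oxo)-lambda6-sulfanylidene)heptan-2-one, via dimethylsulfoxonium methylide 6 (not isolated)
Conditions: 4 (2.2 equiv), KOtBu (2.2 equiv), THF, reflux; then 5 (1 equiv), 0 °C to rt
Reagents that add atoms: none
Why: Corey–Chaykovsky ylide generation followed by C-acylation; a second equivalent of 6 deprotonates the acylsulfoxonium salt to give the stabilised keto ylide.

Step 4
Reactants: 3 2-(benzyloxy)-4-methoxybenzoic acid; 7 1-(dimethyl(oxo)-lambda6-sulfanylidene)heptan-2-one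
Product: 9 8-(benzyloxy)-6-methoxy-3-pentyl-1H-isochromen-1-one, via 2-(benzyloxy)-4-methoxy-6-(2-oxoheptyl)benzoic acid 8 (not isolated)
Conditions: [Cp*RhCl2]2 (cat.), NaOAc, HFIP, 90 °C
Reagents that add atoms: none
Why: This is the known [Cp*RhCl2]2-catalysed (trivalent rhodium) ortho C–H acylmethylation of benzoic acids with sulfoxonium ylides, which ends in 3-substituted isocoumarins. Acetate-assisted concerted metalation–deprotonation of the rhodium carboxylate of 3 at C6 should give a five-membered rhodacycle; ylide 7 then binds through carbon and loses dimethyl sulfoxide to form a rhodium carbene. Migratory insertion makes the C6–CH2 bond in a six-membered rhodacycle, and protodemetalation releases keto acid 8 and the catalyst without an external oxidant. In the hot, weakly acidic medium the carboxyl oxygen of 8 adds to the chain ketone (6-exo-trig) and the lactol dehydrates to the pyranone ring of 9. No stereocentre is formed. Only site selectivity is needed, and the substrate fixes it: C2 is blocked by the benzyloxy group, so C6 is the one ortho C–H bond the carboxylate can reach, while the electron-rich C3 and C5 lie outside the chelate. The benzyl ether also keeps the phenol from intercepting the carbene.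

Step 5
Reactants: 9 8-(benzyloxy)-6-methoxy-3-pentyl-1H-isochromen-1-one
Product: 11 allyl 2-(benzyloxy)-4-methoxy-6-(2-oxoheptyl)benzoate, via potassium keto carboxylate 10 (not isolated)
Conditions: KOH (1.05 equiv), THF/H2O, 50 °C; evaporate; allyl bromide, DMF, rt
Reagents that add atoms: potassium hydroxide, [K+].[OH-]; allyl bromide, C=CCBr
Why: Hydroxide opens the enol lactone by acyl substitution and the expelled enolate tautomerises to the ketone; the carboxylate is then esterified by SN2 attack on allyl bromide. The new bond forms at the allyl carbon, so the hindered carboxyl is never activated and cannot re-close.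

Step 6
Reactants: 11 allyl 2-(benzyloxy)-4-methoxy-6-(2-oxoheptyl)benzoate
Product: 12 allyl 2-(benzyloxy)-4-methoxy-6-[(2-pentyl-1,3-dioxolan-2-yl)methyl]benzoate
Conditions: (TMSOCH2)2, TMSOTf (cat.), CH2Cl2, −78 to −20 °C; then pyridine
Reagents that add atoms: 1,2-bis(trimethylsilyloxy)ethane, C[Si](C)(C)OCCO[Si](C)(C)C
Why: Noyori ketalisation; the aprotic, low-temperature conditions should convert the ketone without acid-promoted lactonisation onto the allyl ester.

Step 7
Reactants: 12 allyl 2-(benzyloxy)-4-methoxy-6-[(2-pentyl-1,3-dioxolan-2-yl)methyl]benzoate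
Product: 13 2-(benzyloxy)-4-methoxy-6-[(2-pentyl-1,3-dioxolan-2-yl)methyl]benzoic acid
Conditions: Pd(PPh3)4 (cat.), morpholine, THF, rt; pH 5 buffer work-up
Reagents that add atoms: none
Why: Tsuji–Trost deallylation; zerovalent palladium ionises the allyl ester and morpholine captures the allyl complex, under neutral conditions that spare the ketal and the benzyl ether. Acid 13 is used at once in step 13.

Step 8
Reactants: 5 hexanoyl chloride
Product: 14 N-methoxy-N-methylhexanamide
Conditions: MeNHOMe·HCl, K2CO3, EtOAc/H2O, 0 °C to rt
Reagents that add atoms: N,O-dimethylhydroxylamine hydrochloride, CNOC.Cl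
Why: Schotten–Baumann N-acylation giving the Weinreb amide.

Step 9
Reactants: 15 methyl 2,4-dihydroxy-6-methylbenzoate (methyl orsellinate)
Product: 16 methyl 4-(benzyloxy)-2-hydroxy-6-methylbenzoate
Conditions: BnBr (1.05 equiv), K2CO3, acetone, reflux
Reagents that add atoms: benzyl bromide, BrCc1ccccc1
Why: Williamson etherification; the 2-OH is hydrogen-bonded to the ester carbonyl and much less nucleophilic, so one equivalent of halide should alkylate the 4-OH selectively.

Step 10
Reactants: 16 methyl 4-(benzyloxy)-2-hydroxy-6-methylbenzoate
Product: 17 methyl 4-(benzyloxy)-2-methoxy-6-methylbenzoate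
Conditions: MeI (excess), K2CO3, DMF, 50 °C
Reagents that add atoms: iodomethane, CI
Why: Williamson O-methylation of the chelated phenol under more forcing conditions.

Step 11
Reactants: 17 methyl 4-(benzyloxy)-2-methoxy-6-methylbenzoate; 14 N-methoxy-N-methylhexanamide
Product: 19 methyl 4-(benzyloxy)-2-methoxy-6-(2-oxoheptyl)benzoate, via lithiated toluate 18 (not isolated)
Conditions: LiN(iPr)2 (LDA, 2 equiv), THF, −78 °C; then 14, −78 to −40 °C; aq NH4Cl
Reagents that add atoms: none
Why: Lateral lithiation of the ortho-toluate and acylation with a Weinreb amide; the chelated tetrahedral adduct prevents over-addition and keeps the ketone masked until the quench, so enolate closure onto the ester is not expected.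

Step 12
Reactants: 19 methyl 4-(benzyloxy)-2-methoxy-6-(2-oxoheptyl)benzoate
Product: 20 methyl 4-hydroxy-2-methoxy-6-(2-oxoheptyl)benzoate
Conditions: H2 (1 atm), 10% Pd/C, EtOAc, rt
Reagents that add atoms: none
Why: Hydrogenolysis of the benzyl aryl ether; the non-conjugated ketone and the methyl ester are not reduced.

Step 13
Reactants: 13 2-(benzyloxy)-4-methoxy-6-[(2-pentyl-1,3-dioxolan-2-yl)methyl]benzoic acid; 20 methyl 4-hydroxy-2-methoxy-6-(2-oxoheptyl)benzoate
Product: 21 3-methoxy-4-(methoxycarbonyl)-5-(2-oxoheptyl)phenyl 2-(benzyloxy)-4-methoxy-6-[(2-pentyl-1,3-dioxolan-2-yl)methyl]benzoate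
Conditions: EDC·HCl, DMAP, CH2Cl2, 0 °C to rt
Reagents that add atoms: none
Why: Steglich esterification, the standard depside-forming reaction between a 2,6-disubstituted benzoic acid and a phenol. The ring A ketone is masked, so the activated acid cannot collapse to 9, and DMAP is too weak a base to cyclise the ring B keto ester.

Step 14
Reactants: 21 3-methoxy-4-(methoxycarbonyl)-5-(2-oxoheptyl)phenyl 2-(benzyloxy)-4-methoxy-6-[(2-pentyl-1,3-dioxolan-2-yl)methyl]benzoate
Product: 22 3-methoxy-4-(methoxycarbonyl)-5-(2-oxoheptyl)phenyl 2-(benzyloxy)-4-methoxy-6-(2-oxoheptyl)benzoate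
Conditions: 1 M aq HCl, THF, rt
Reagents that add atoms: water, O
Why: Acid-catalysed hydrolysis of the dioxolane through an oxocarbenium ion; dilute acid at room temperature should leave the twisted, shielded aryl ester, the methyl ester and the benzyl ether intact.

Step 15
Reactants: 22 3-methoxy-4-(methoxycarbonyl)-5-(2-oxoheptyl)phenyl 2-(benzyloxy)-4-methoxy-6-(2-oxoheptyl)benzoate
Product: 23 gustastatin
Conditions: H2 (1 atm), 10% Pd/C, EtOAc, rt
Reagents that add atoms: none
Why: Hydrogenolysis of the last benzyl ether under neutral conditions, so the acid- and base-sensitive keto depside is released without further reagents.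

## Compound list

1 | 2-hydroxy-4-methoxybenzoic acid | COc1ccc(C(=O)O)c(O)c1 | starting material
2 | benzyl 2-(benzyloxy)-4-methoxybenzoate | COc1ccc(C(=O)OCc2ccccc2)c(OCc2ccccc2)c1 | intermediate
3 | 2-(benzyloxy)-4-methoxybenzoic acid | COc1ccc(C(=O)O)c(OCc2ccccc2)c1 | intermediate
4 | trimethylsulfoxonium iodide | C[S+](C)(C)=O.[I-] | starting material
5 | hexanoyl chloride | CCCCCC(=O)Cl | starting material
6 | dimethylsulfoxonium methylide | C=S(C)(C)=O | intermediate (not isolated)
7 | 1-(dimethyl(oxo)-lambda6-sulfanylidene)heptan-2-one | CCCCCC(=O)C=S(C)(C)=O | intermediate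
8 | 2-(benzyloxy)-4-methoxy-6-(2-oxoheptyl)benzoic acid | CCCCCC(=O)Cc1cc(OC)cc(OCc2ccccc2)c1C(=O)O | intermediate (not isolated)
9 | 8-(benzyloxy)-6-methoxy-3-pentyl-1H-isochromen-1-one | CCCCCC1=Cc2cc(OC)cc(OCc3ccccc3)c2C(=O)O1 | intermediate
10 | potassium 2-(benzyloxy)-4-methoxy-6-(2-oxoheptyl)benzoate | CCCCCC(=O)Cc1cc(OC)cc(OCc2ccccc2)c1C(=O)[O-].[K+] | intermediate (not isolated)
11 | allyl 2-(benzyloxy)-4-methoxy-6-(2-oxoheptyl)benzoate | CCCCCC(=O)Cc1cc(OC)cc(OCc2ccccc2)c1C(=O)OCC=C | intermediate
12 | allyl 2-(benzyloxy)-4-methoxy-6-[(2-pentyl-1,3-dioxolan-2-yl)methyl]benzoate | CCCCCC1(Cc2cc(OC)cc(OCc3ccccc3)c2C(=O)OCC=C)OCCO1 | intermediate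
13 | 2-(benzyloxy)-4-methoxy-6-[(2-pentyl-1,3-dioxolan-2-yl)methyl]benzoic acid | CCCCCC1(Cc2cc(OC)cc(OCc3ccccc3)c2C(=O)O)OCCO1 | intermediate
14 | N-methoxy-N-methylhexanamide | CCCCCC(=O)N(C)OC | intermediate
15 | methyl 2,4-dihydroxy-6-methylbenzoate (methyl orsellinate) | Cc1cc(O)cc(O)c1C(=O)OC | starting material
16 | methyl 4-(benzyloxy)-2-hydroxy-6-methylbenzoate | Cc1cc(OCc2ccccc2)cc(O)c1C(=O)OC | intermediate
17 | methyl 4-(benzyloxy)-2-methoxy-6-methylbenzoate | Cc1cc(OCc2ccccc2)cc(OC)c1C(=O)OC | intermediate
18 | methyl 4-(benzyloxy)-2-(lithiomethyl)-6-methoxybenzoate | [Li]Cc1cc(OCc2ccccc2)cc(OC)c1C(=O)OC | intermediate (not isolated)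
19 | methyl 4-(benzyloxy)-2-methoxy-6-(2-oxoheptyl)benzoate | CCCCCC(=O)Cc1cc(OCc2ccccc2)cc(OC)c1C(=O)OC | intermediate
20 | methyl 4-hydroxy-2-methoxy-6-(2-oxoheptyl)benzoate | CCCCCC(=O)Cc1cc(O)cc(OC)c1C(=O)OC | intermediate
21 | 3-methoxy-4-(methoxycarbonyl)-5-(2-oxoheptyl)phenyl 2-(benzyloxy)-4-methoxy-6-[(2-pentyl-1,3-dioxolan-2-yl)methyl]benzoate | CCCCCC1(Cc2cc(OC)cc(OCc3ccccc3)c2C(=O)Oc2cc(CC(=O)CCCCC)c(C(=O)OC)c(OC)c2)OCCO1 | intermediate
22 | 3-methoxy-4-(methoxycarbonyl)-5-(2-oxoheptyl)phenyl 2-(benzyloxy)-4-methoxy-6-(2-oxoheptyl)benzoate | CCCCCC(=O)Cc1cc(OC)cc(OCc2ccccc2)c1C(=O)Oc1cc(CC(=O)CCCCC)c(C(=O)OC)c(OC)c1 | intermediate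
23 | gustastatin | CCCCCC(=O)Cc1cc(OC)cc(O)c1C(=O)Oc1cc(CC(=O)CCCCC)c(C(=O)OC)c(OC)c1 | target

## Step count and least certain steps

Total step count: 15. Longest linear sequence: 9 steps (steps 1, 2, 4, 5, 6, 7, 13, 14, 15, from 1).

**Step 4 (key step).** The rhodium carbene may insert into the carboxylic O–H bond instead of following C–H metalation, which would esterify the acid with the acylmethyl group. Metalation at a position meta to both donors may also be slow, and cyclodehydration of 8 may stop at the lactol stage. Fallback: set out from 15 and build the chain by toluate chemistry.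
- Selective 4-O-methylation of 15 (MeI, 1 equiv, K2CO3, acetone) should give methyl 2-hydroxy-4-methoxy-6-methylbenzoate F1.
- Benzylation (BnBr, K2CO3, DMF) should give methyl 2-(benzyloxy)-4-methoxy-6-methylbenzoate F2.
- Lateral lithiation with LiN(iPr)2 and acylation with 14 should give methyl 2-(benzyloxy)-4-methoxy-6-(2-oxoheptyl)benzoate F3.
- Heating F3 with TsOH in toluene should close the enol lactone with loss of methanol, returning to the route at 9.

**Step 13.** Acyl transfer from the 2,6-disubstituted acyl donor to the phenol may be slower than rearrangement of the O-acylisourea to an N-acylurea, and the ketal oxygen may take part in the activated acyl group. Fallback: from 13, cyanuric fluoride and pyridine in CH2Cl2 should give 2-(benzyloxy)-4-methoxy-6-[(2-pentyl-1,3-dioxolan-2-yl)methyl]benzoyl fluoride F4, a small and isolable acyl donor. F4 is then coupled with 20 using DMAP and Et3N, returning at 21.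

**Step 14.** Once the ring A ketone is free, acid may promote enol lactonisation onto the aryl ester with expulsion of the ring B phenol, in competition with ketal hydrolysis. Fallback: from 21, hydrogenolysis first (H2, Pd/C, EtOAc) should give 3-methoxy-4-(methoxycarbonyl)-5-(2-oxoheptyl)phenyl 2-hydroxy-4-methoxy-6-[(2-pentyl-1,3-dioxolan-2-yl)methyl]benzoate F5. Its salicylate hydrogen bond should make the ester less electrophilic. The ketal is then exchanged under neutral conditions (I2 cat., acetone, rt), returning at 23.

**Step 5.** Residual base may cause C-allylation of the benzylic methylene of the ketone, and the lactone may re-close during concentration. Fallback: from 9, direct alcoholysis of the enol lactone in allyl alcohol with catalytic NaOCH2CH=CH2 at 0 °C, so that no alkyl halide is present; it returns at 11 and makes no new compound (F0). This variant carries its own risk of Dieckmann closure to a naphthalenediol, which is why it is not the first choice.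

**Step 7.** The free carboxylic acid may catalyse loss of its own neighbouring ketal and re-lactonise during isolation. Fallback: from 12, deallylation with Pd(PPh3)4 and sodium 2-ethylhexanoate should precipitate sodium 2-(benzyloxy)-4-methoxy-6-[(2-pentyl-1,3-dioxolan-2-yl)methyl]benzoate F6 without passing through the free acid. F6 is coupled directly with 20 using 2-chloro-1-methylpyridinium iodide and Et3N, returning at 21.

## Further compounds

F1 | step 4 | methyl 2-hydroxy-4-methoxy-6-methylbenzoate | Cc1cc(OC)cc(O)c1C(=O)OC
F2 | step 4 | methyl 2-(benzyloxy)-4-methoxy-6-methylbenzoate | Cc1cc(OC)cc(OCc2ccccc2)c1C(=O)OC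
F3 | step 4 | methyl 2-(benzyloxy)-4-methoxy-6-(2-oxoheptyl)benzoate | CCCCCC(=O)Cc1cc(OC)cc(OCc2ccccc2)c1C(=O)OC
F4 | step 13 | 2-(benzyloxy)-4-methoxy-6-[(2-pentyl-1,3-dioxolan-2-yl)methyl]benzoyl fluoride | CCCCCC1(Cc2cc(OC)cc(OCc3ccccc3)c2C(=O)F)OCCO1
F5 | step 14 | 3-methoxy-4-(methoxycarbonyl)-5-(2-oxoheptyl)phenyl 2-hydroxy-4-methoxy-6-[(2-pentyl-1,3-dioxolan-2-yl)methyl]benzoate | CCCCCC1(Cc2cc(OC)cc(O)c2C(=O)Oc2cc(CC(=O)CCCCC)c(C(=O)OC)c(OC)c2)OCCO1
F0 | step 5 | none | none
F6 | step 7 | sodium 2-(benzyloxy)-4-methoxy-6-[(2-pentyl-1,3-dioxolan-2-yl)methyl]benzoate | CCCCCC1(Cc2cc(OC)cc(OCc3ccccc3)c2C(=O)[O-])OCCO1.[Na+]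
A1 | alternative 1 | methyl 4-(benzyloxy)-2-methoxy-6-(2-methoxy-2-oxoethyl)benzoate | COC(=O)Cc1cc(OCc2ccccc2)cc(OC)c1C(=O)OC
A2 | alternative 1 | 5-(benzyloxy)-3-methoxy-2-(trimethylsilyl)phenyl trifluoromethanesulfonate | COc1cc(OCc2ccccc2)cc(OS(=O)(=O)C(F)(F)F)c1[Si](C)(C)C
A3 | alternative 1 | dimethyl malonate | COC(=O)CC(=O)OC
A4 | alternative 2 | 3-methoxy-4-(methoxycarbonyl)-5-[(2-pentyl-1,3-dioxolan-2-yl)methyl]phenyl 2,4-dihydroxy-6-[(2-pentyl-1,3-dioxolan-2-yl)methyl]benzoate | CCCCCC1(OCCO1)Cc1cc(O)cc(O)c1C(=O)Oc1cc(CC2(CCCCC)OCCO2)c(C(=O)OC)c(OC)c1
A5 | alternative 2 | 3-methoxy-4-(methoxycarbonyl)-5-[(2-pentyl-1,3-dioxolan-2-yl)methyl]phenyl 3,5,7-trioxo-8-(2-pentyl-1,3-dioxolan-2-yl)octanoate | CCCCCC1(CC(=O)CC(=O)CC(=O)CC(=O)Oc2cc(CC3(CCCCC)OCCO3)c(C(=O)OC)c(OC)c2)OCCO1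
A6 | alternative 3 | 3-methoxy-4-(methoxycarbonyl)-5-[(2-pentyl-1,3-dioxolan-2-yl)methyl]phenyl 2-hydroxy-4-methoxy-6-[(2-pentyl-1,3-dioxolan-2-yl)methyl]benzoate | CCCCCC1(OCCO1)Cc1cc(OC)cc(O)c1C(=O)Oc1cc(CC2(CCCCC)OCCO2)c(C(=O)OC)c(OC)c1
A7 | alternative 3 | 3-methoxy-4-(methoxycarbonyl)-5-[(2-pentyl-1,3-dioxolan-2-yl)methyl]phenyl 4-(2-pentyl-1,3-dioxolan-2-yl)but-2-ynoate | CCCCCC1(CC#CC(=O)Oc2cc(CC3(CCCCC)OCCO3)c(C(=O)OC)c(OC)c2)OCCO1
A8 | alternative 3 | [(1,3-dimethoxybuta-1,3-dien-1-yl)oxy]trimethylsilane | C=C(OC)C=C(OC)O[Si](C)(C)C
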